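**Plan**

- Retrosynthetic cuts, in order: the phenol silyl ether and the two aldehydes (from an 11,12-diol); C12–O (allylic oxidation of the C8 methyl); C9–C11 (hydroboration of a C9=C11 methylene made from a C9 ketone); the acyl–O1 ester bond; ring A at C3–C4; then C10–C1 (aldol with acrolein) and C10–CH3 (enolate methylation).
- Forward: ring B is (R)-carvone from the start (carvone C1/C2/C3/C4/C5/C6 = drimane C9/C8/C7/C6/C5/C10; ring methyl = C12; isopropenyl = C4 with its two future methyls). C10 is made quaternary, ring A is closed last, then C11, C12 and the ester are set.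
- Enabling feature: the gem-dimethyl carbon C4 sits on the ring-fusion CH (C5), and the C1 oxygen lies three bonds from C4 on quaternary C10 (C4–C3–C2–C1(O)–C10). This is the pattern left when a tertiary radical (isopropenyl + H•) adds to a vinyl ketone.
- Stereochemistry: C5 from (R)-carvone; C10 by aldol anti to the isopropenyl group, which fixes the trans ring fusion before ring A exists; 1β-OH by axial hydride attack; 9α-H/9β-C11 by α-face hydroboration opposite the 10β-methyl.
- The phenol is carried as a TIPS ether (one side step) and freed last.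

Key step: step 4

Remark: drimane numbering (C11 on C9, C12 on C8) is used for all ring positions, and 3 is carried on as its C6-epimer mixture because both epimers give the same enolate 5.

**Step 1**
Reactants: 1 (R)-(−)-carvone
Product: 3 (5R)-6-methylcarvone (C6 epimers), via carvone lithium enolate 2 (not isolated)
Conditions: LDA (1.1 equiv), THF, −78 °C; MeI, −78 → 0 °C
Reagents that add atoms: iodomethane, CI
Why: Kinetic α′-deprotonation of carvone and SN2 methylation of the cross-conjugated enolate (enolate alkylation) is standard, and the new C6 configuration is irrelevant because C6 is re-enolised in step 2.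

**Step 2**
Reactants: 3 (5R)-6-methylcarvone; 4 acrolein
Product: 6 6-(1-hydroxyprop-2-enyl)-6-methylcarvone (hydroxyallyl trans to isopropenyl; carbinol epimers), via 6-methylcarvone lithium enolate 5 (not isolated)
Conditions: LDA (1.1 equiv), THF, −78 °C; acrolein, −78 °C; AcOH quench at −78 °C
Reagents that add atoms: none
Why: The tetrasubstituted lithium enolate should add 1,2 to acrolein (lithium aldol addition) on the face anti to the neighbouring isopropenyl group, which places the new chain trans and the methyl cis to it and so sets C10; the carbinol centre is removed in step 3.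

**Step 3**
Reactants: 6 6-(1-hydroxyprop-2-enyl)-6-methylcarvone
Product: 7 (5S,6R)-2,6-dimethyl-6-(prop-2-enoyl)-5-(prop-1-en-2-yl)cyclohex-2-en-1-one (acryloyl trans to isopropenyl)
Conditions: Dess–Martin periodinane, CH2Cl2, 0 °C → rt
Reagents that add atoms: none
Why: Dess–Martin oxidation of the secondary allylic alcohol should give the non-enolisable 2,2-disubstituted 1,3-diketone under near-neutral conditions without retro-aldol cleavage, and the quaternary centre cannot epimerise.

**Step 4**
Reactants: 7 (5S,6R)-2,6-dimethyl-6-(prop-2-enoyl)-5-(prop-1-en-2-yl)cyclohex-2-en-1-one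
Product: 8 11-nordrim-7-ene-1,9-dione (trans-decalin, 5α-H, 10β-CH3)
Conditions: Fe(acac)3 (0.3 equiv), PhSiH3 (2.5 equiv), EtOH/(CH2OH)2 5:1, 0.02 M, 60 °C
Reagents that add atoms: none
Why: An iron hydride formed from Fe(acac)3, PhSiH3 and ethanol transfers H• to the CH2 terminus of the isopropenyl group, the nucleophilic tertiary radical at C4 adds to the unsubstituted β-carbon C3 of the vinyl ketone on C10, and the α-keto radical at C2 is reduced by Fe(II) to the enolate and protonated, which returns Fe(III). The closest known reaction type is the iron-catalysed MHAT reductive olefin coupling (HAT-initiated Giese addition of an unactivated alkene to an enone), here in its intramolecular form. Ring A is closed in the 6-endo-trig mode by the C3–C4 bond, which in the same event turns the isopropenyl group into the gem-dimethyl quaternary C4. No stereocentre is created (C4 carries two methyls, C2 and C3 are CH2); the trans ring fusion follows from the trans C5/C10 relationship of the two reacting arms set in step 2, which can meet only when both are equatorial. The step needs HAT to the isopropenyl group and not to the two enone double bonds, and 6-endo rather than 5-exo attack: electron-poor alkenes accept H• slowly and act only as radical traps, C7 of the ring enone would give a four-membered ring, and attack at the α-carbon C2 is polarity-mismatched. High dilution should keep the radical from adding to a second molecule of 7.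

**Step 5**
Reactants: 8 11-nordrim-7-ene-1,9-dione
Product: 9 1β-hydroxy-11-nordrim-7-en-9-one
Conditions: NaBH4 (1 equiv), MeOH/CH2Cl2 1:1, −78 °C
Reagents that add atoms: none
Why: Borohydride at low temperature should reduce the saturated C1 ketone in preference to the conjugated C9 carbonyl (chemoselective ketone-over-enone reduction), and axial hydride delivery from the α-face, anti to the axial 10β-methyl, sets the equatorial 1β-OH.

**Step 6**
Reactants: 9 1β-hydroxy-11-nordrim-7-en-9-one
Product: 10 drima-7,9(11)-dien-1β-ol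
Conditions: Zn, CH2Br2, TiCl4 (Lombardo reagent, excess), THF/CH2Cl2, 0 °C → rt
Reagents that add atoms: dibromomethane, BrCBr
Why: Lombardo methylenation is non-basic, tolerates a free hydroxyl and should not trigger retro-aldol opening of the β-hydroxy ketone, and the C9 carbonyl can only give the exocyclic C9=C11 alkene.

**Step 7**
Reactants: 11 p-coumaric acid
Product: 13 (E)-4-(triisopropylsilyloxy)cinnamic acid, via bis-TIPS silyl ester 12 (not isolated)
Conditions: TIPSCl (2.2 equiv), imidazole, DMF, rt; then AcOH/THF/H2O, rt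
Reagents that add atoms: chlorotriisopropylsilane, CC(C)[Si](Cl)(C(C)C)C(C)C
Why: Exhaustive silylation followed by selective hydrolysis of the much more labile silyl ester should leave the aryl TIPS ether, which masks the phenol through acylation, SeO2 and Swern conditions.

**Step 8**
Reactants: 10 drima-7,9(11)-dien-1β-ol; 13 (E)-4-(triisopropylsilyloxy)cinnamic acid
Product: 15 drima-7,9(11)-dien-1β-yl (E)-4-(triisopropylsilyloxy)cinnamate, via Yamaguchi mixed anhydride 14 (not isolated)
Conditions: 13 (2 equiv), 2,4,6-Cl3C6H2COCl, Et3N, THF, rt; then 10, DMAP, toluene, 60 °C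
Reagents that add atoms: none
Why: Yamaguchi esterification through the mixed anhydride and the DMAP acylpyridinium is the standard method for hindered secondary alcohols, and C1 keeps its configuration because its C–O bond is not touched.

**Step 9**
Reactants: 15 drima-7,9(11)-dien-1β-yl (E)-4-(triisopropylsilyloxy)cinnamate
Product: 17 11-hydroxydrim-7-en-1β-yl (E)-4-(triisopropylsilyloxy)cinnamate (9α-H, 9β-CH2OH), via C11 alkyl-9-BBN borane 16 (not isolated)
Conditions: 9-BBN (3 equiv), THF, 0 °C → rt; then 30% H2O2, aq NaOAc, 0 °C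
Reagents that add atoms: hydrogen peroxide, OO
Why: 9-BBN should hydroborate the 1,1-disubstituted diene terminus (boron to C11) in preference to the trisubstituted C7=C8 and the electron-poor cinnamate alkene, delivering H to C9 from the α-face because the β-face is blocked by the axial 10β-methyl (hydroboration–oxidation with buffered peroxide).

**Step 10**
Reactants: 17 11-hydroxydrim-7-en-1β-yl (E)-4-(triisopropylsilyloxy)cinnamate
Product: 18 11,12-dihydroxydrim-7-en-1β-yl (E)-4-(triisopropylsilyloxy)cinnamate
Conditions: SeO2 (0.5 equiv), t-BuOOH (3 equiv), CH2Cl2, 0 °C → rt; then NaBH4, MeOH, 0 °C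
Reagents that add atoms: selenium dioxide, O=[Se]=O; tert-butyl hydroperoxide, CC(C)(C)OO
Why: The Riley-type SeO2 ene reaction/[2,3]-shift should attack the (E)-methyl on the more substituted alkene carbon C8 (CH3 preferred over the hindered C9 methine), as known for drimenol-type substrates, and the borohydride finish returns any over-oxidised enal or its lactol to the diol.

**Step 11**
Reactants: 18 11,12-dihydroxydrim-7-en-1β-yl (E)-4-(triisopropylsilyloxy)cinnamate
Product: 19 11,12-dioxodrim-7-en-1β-yl (E)-4-(triisopropylsilyloxy)cinnamate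
Conditions: (COCl)2, DMSO, CH2Cl2, −78 °C; Et3N, −78 → −30 °C, cold quench
Reagents that add atoms: none
Why: Swern oxidation is the established way from drim-7-ene-11,12-diols to the 11,12-dialdehydes without double-bond migration, and amine addition and quench at low temperature should preserve the epimerisable 9β-CHO.

**Step 12**
Reactants: 19 11,12-dioxodrim-7-en-1β-yl (E)-4-(triisopropylsilyloxy)cinnamate
Product: 20 1β-(p-coumaroyloxy)polygodial, (1R,5S,9R,10S), the target
Conditions: TBAF (1.1 equiv), AcOH (1.5 equiv), THF, 0 °C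
Reagents that add atoms: none
Why: Fluoride should cleave the aryl silyl ether within minutes at 0 °C, and the acetic acid buffer keeps the medium non-basic so that the C9 aldehyde does not epimerise and the cinnamate is untouched.

**Compound list**

1 | (R)-(−)-carvone | CC1=CC[C@H](CC1=O)C(C)=C | starting material
2 | carvone lithium enolate (kinetic, C1–O/C6) | CC1=CC[C@@H](C(C)=C)C=C1O[Li] | intermediate
3 | (5R)-6-methylcarvone, C6 epimers | CC1C(=O)C(C)=CC[C@H]1C(C)=C | intermediate
4 | acrolein | C=CC=O | starting material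
5 | 6-methylcarvone lithium enolate | CC1=CC[C@@H](C(C)=C)C(C)=C1O[Li] | intermediate
6 | 6-(1-hydroxyprop-2-enyl)-6-methylcarvone, hydroxyallyl trans to isopropenyl, carbinol epimers | C=CC(O)[C@]1(C)C(=O)C(C)=CC[C@H]1C(C)=C | intermediate
7 | (5S,6R)-2,6-dimethyl-6-(prop-2-enoyl)-5-(prop-1-en-2-yl)cyclohex-2-en-1-one | C=CC(=O)[C@]1(C)C(=O)C(C)=CC[C@H]1C(C)=C | intermediate
8 | 11-nordrim-7-ene-1,9-dione (5α-H, 10β-CH3) | CC1(C)CCC(=O)[C@]2(C)C(=O)C(C)=CC[C@@H]12 | intermediate
9 | 1β-hydroxy-11-nordrim-7-en-9-one | CC1(C)CC[C@@H](O)[C@]2(C)C(=O)C(C)=CC[C@@H]12 | intermediate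
10 | drima-7,9(11)-dien-1β-ol | CC1(C)CC[C@@H](O)[C@]2(C)C(=C)C(C)=CC[C@@H]12 | intermediate
11 | p-coumaric acid | OC(=O)/C=C/c1ccc(O)cc1 | starting material
12 | triisopropylsilyl (E)-4-(triisopropylsilyloxy)cinnamate | CC(C)[Si](OC(=O)/C=C/c1ccc(O[Si](C(C)C)(C(C)C)C(C)C)cc1)(C(C)C)C(C)C | intermediate
13 | (E)-4-(triisopropylsilyloxy)cinnamic acid | CC(C)[Si](Oc1ccc(/C=C/C(=O)O)cc1)(C(C)C)C(C)C | intermediate
14 | (E)-4-(triisopropylsilyloxy)cinnamic 2,4,6-trichlorobenzoic anhydride | CC(C)[Si](Oc1ccc(/C=C/C(=O)OC(=O)c2c(Cl)cc(Cl)cc2Cl)cc1)(C(C)C)C(C)C | intermediate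
15 | drima-7,9(11)-dien-1β-yl (E)-4-(triisopropylsilyloxy)cinnamate | CC1(C)CC[C@@H](OC(=O)/C=C/c3ccc(O[Si](C(C)C)(C(C)C)C(C)C)cc3)[C@]2(C)C(=C)C(C)=CC[C@@H]12 | intermediate
16 | B-(1β-acyloxydrim-7-en-11-yl)-9-borabicyclo[3.3.1]nonane (acyl = (E)-4-TIPSO-cinnamoyl) | CC1(C)CC[C@@H](OC(=O)/C=C/c3ccc(O[Si](C(C)C)(C(C)C)C(C)C)cc3)[C@]2(C)[C@@H](CB4C5CCCC4CCC5)C(C)=CC[C@@H]12 | intermediate
17 | 11-hydroxydrim-7-en-1β-yl (E)-4-(triisopropylsilyloxy)cinnamate | CC1(C)CC[C@@H](OC(=O)/C=C/c3ccc(O[Si](C(C)C)(C(C)C)C(C)C)cc3)[C@]2(C)[C@@H](CO)C(C)=CC[C@@H]12 | intermediate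
18 | 11,12-dihydroxydrim-7-en-1β-yl (E)-4-(triisopropylsilyloxy)cinnamate | CC1(C)CC[C@@H](OC(=O)/C=C/c3ccc(O[Si](C(C)C)(C(C)C)C(C)C)cc3)[C@]2(C)[C@@H](CO)C(CO)=CC[C@@H]12 | intermediate
19 | 11,12-dioxodrim-7-en-1β-yl (E)-4-(triisopropylsilyloxy)cinnamate | CC1(C)CC[C@@H](OC(=O)/C=C/c3ccc(O[Si](C(C)C)(C(C)C)C(C)C)cc3)[C@]2(C)[C@@H](C=O)C(C=O)=CC[C@@H]12 | intermediate
20 | 1β-(p-coumaroyloxy)polygodial, (1R,5S,9R,10S) | CC1(C)CC[C@@H](OC(=O)/C=C/c2ccc(O)cc2)[C@]2(C)[C@@H](C=O)C(C=O)=CC[C@@H]12 | target

**Step count**

Total steps: 12. Longest linear sequence: 11 (steps 1–6 and 8–12, from (R)-carvone); step 7 is a one-step side branch.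

**Steps most likely to fail**

Step 6. The bulky zinc/titanium methylene reagent may fail to add to the C9 carbonyl, which is screened by quaternary C10, the C8 methyl and the peri 1β-oxygen, or Lewis-acid-induced retro-aldol opening of ring A may compete. The fallback sets out from 9. The hydroxyl is silylated (TESOTf, 2,6-lutidine) to 1β-(triethylsilyloxy)-11-nordrim-7-en-9-one F1. The small, hard nucleophile Me3SiCH2Li/CeCl3 is then added 1,2 to the enone to give the β-hydroxysilane F2. Aqueous HF in MeCN should effect Peterson elimination and loss of the TES group in one operation, which comes back to the route at 10.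

Step 8. Acyl transfer to the neopentyl-type 1β-hydroxyl may be too slow, so that the mixed anhydride is consumed unproductively. The fallback sets out from 10. Acylation with diethylphosphonoacetic acid (DCC, DMAP), which proceeds through a sterically undemanding phosphonoketene, should give drima-7,9(11)-dien-1β-yl (diethoxyphosphoryl)acetate F3. A Horner–Wadsworth–Emmons reaction (LiCl, DBU, MeCN) with 4-(triisopropylsilyloxy)benzaldehyde F4 (from 4-hydroxybenzaldehyde, TIPSCl, imidazole) then builds the (E)-cinnamate on the oxygen already in place and comes back at 15.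

Step 9. Chemoselectivity may be lost (conjugate reduction or hydroboration of the cinnamate double bond), or the hindered diene terminus may react too slowly. The fallback sets out from 10 and hydroborates before acylation:
- Excess 9-BBN gives the O,C-bis-boryl intermediate F5, which is oxidised (H2O2, NaOH) to drim-7-ene-1β,11-diol F6.
- SeO2/t-BuOOH followed by NaBH4 gives drim-7-ene-1β,11,12-triol F7.
- TESCl (2.2 equiv)/imidazole should silylate only the two primary hydroxyls, giving 11,12-bis(triethylsilyloxy)drim-7-en-1β-ol F8.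
- Yamaguchi acylation with 13 (through 14) gives the ester F9.
- PPTS in MeOH removes both TES ethers while the aryl TIPS ether stays, and the route is rejoined at 18.

**Further compounds**

F1 | step 6 | 1β-(triethylsilyloxy)-11-nordrim-7-en-9-one | CC1(C)CC[C@@H](O[Si](CC)(CC)CC)[C@]2(C)C(=O)C(C)=CC[C@@H]12
F2 | step 6 | 1β-(triethylsilyloxy)-9-[(trimethylsilyl)methyl]-11-nordrim-7-en-9-ol | CC1(C)CC[C@@H](O[Si](CC)(CC)CC)[C@]2(C)C(O)(C[Si](C)(C)C)C(C)=CC[C@@H]12
F3 | step 8 | drima-7,9(11)-dien-1β-yl (diethoxyphosphoryl)acetate | CC1(C)CC[C@@H](OC(=O)CP(=O)(OCC)OCC)[C@]2(C)C(=C)C(C)=CC[C@@H]12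
F4 | step 8 | 4-(triisopropylsilyloxy)benzaldehyde | CC(C)[Si](Oc1ccc(C=O)cc1)(C(C)C)C(C)C
F5 | step 9 | 1β-O,11-C-bis(9-borabicyclo[3.3.1]nonan-9-yl)drim-7-en-1-ol | CC1(C)CC[C@@H](OB3C4CCCC3CCC4)[C@]2(C)[C@@H](CB5C6CCCC5CCC6)C(C)=CC[C@@H]12
F6 | step 9 | drim-7-ene-1β,11-diol | CC1(C)CC[C@@H](O)[C@]2(C)[C@@H](CO)C(C)=CC[C@@H]12
F7 | step 9 | drim-7-ene-1β,11,12-triol | CC1(C)CC[C@@H](O)[C@]2(C)[C@@H](CO)C(CO)=CC[C@@H]12
F8 | step 9 | 11,12-bis(triethylsilyloxy)drim-7-en-1β-ol | CC1(C)CC[C@@H](O)[C@]2(C)[C@@H](CO[Si](CC)(CC)CC)C(CO[Si](CC)(CC)CC)=CC[C@@H]12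
F9 | step 9 | 11,12-bis(triethylsilyloxy)drim-7-en-1β-yl (E)-4-(triisopropylsilyloxy)cinnamate | CC1(C)CC[C@@H](OC(=O)/C=C/c3ccc(O[Si](C(C)C)(C(C)C)C(C)C)cc3)[C@]2(C)[C@@H](CO[Si](CC)(CC)CC)C(CO[Si](CC)(CC)CC)=CC[C@@H]12
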